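The runs stem from a simulated flask for substances that don't exist, and the scatter is random.

Take the charge of G as your unit: every amount here is a fraction of it, and Q counts in equivalents of it.

the same everywhere: G 0.25 M

| charge | Q | remark | time |
|---|---|---|---|
| epsilon | 1.1 equiv | run made earlier |  |
| beta | 1.6 equiv | run made earlier |  |
| zeta | 2.6 equiv | run made earlier |  |
| birch | 0.900 equiv |  | 2.5 d |
| cedar | 2.70 equiv |  | 2.5 d |

| run | time / h | G / % | L / % | X / % | D / % |
|---|---|---|---|---|---|
| epsilon | 4.00 | 80.9 | 0 | 0.1 | 17.0 |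
| epsilon | 10.0 | 67.8 | 0.3 | 6.0 | 25.3 |
| epsilon | 20.0 | 59.7 | 2.6 | 13.9 | 26.6 |
| epsilon | 30.0 | 54.1 | 4.8 | 18.6 | 27.6 |
| epsilon | 40.0 | 49.6 | 4.2 | 23.4 | 22.4 |
| beta | 8.00 | 60.3 | 2.7 | 3.0 | 33.9 |
| beta | 15.0 | 52.8 | 0 | 10.9 | 35.3 |
| beta | 25.0 | 42.9 | 1.5 | 19.5 | 32.6 |
| beta | 30.0 | 40.4 | 4.7 | 24.8 | 33.9 |
| beta | 40.0 | 36.2 | 6.0 | 30.8 | 28.6 |
| zeta | 8.00 | 44.7 | 1.6 | 8.4 | 47.3 |
| zeta | 15.0 | 33.6 | 2.0 | 18.1 | 48.6 |
| zeta | 25.0 | 26.4 | 4.4 | 28.2 | 41.7 |
| zeta | 30.0 | 22.1 | 8.0 | 32.6 | 40.7 |
| zeta | 40.0 | 21.0 | 8.2 | 38.0 | 32.4 |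

(readings scatter by 1 percentage point)

- the numbers in the tables scatter with a standard deviation of 1 percentage point
- what may be going on: G + Q <-> D; D <-> X + Z; X <-> L; Q <-> J

- which of these there is most of at the end, counted by the G in it, birch (X / L / D / G)
- which of these there is most of at the end, counted by the G in it, cedar (X / L / D / G)
- the largest of these amounts at the end, in percent of the G charged, birch
- the largest of these amounts at the end, in percent of the G charged, cedar

What does the first step leave free? Each G that has reacted took one Q with it, so the Q not yet taken, free or parked as J, forms a pool p: the Q charge less the fraction of G gone. If G + Q ⇌ D keeps pace (a pre-equilibrium), D/G should follow p. At the last readings D/(G·p) is 0.758 in epsilon, 0.821 in beta and 0.852 in zeta, while the charge runs from 1.1 equiv to 2.6 equiv. Their mean, 0.810, is what I call the hold: D per G per equivalent of pool.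

How much has left the store G + D? On the scheme X + L grow from D, so zeta's gain from 15.0 h to 40.0 h, divided by mean D and the time between, gives a drain constant of 0.0258 h⁻¹.

So, by my reckoning, birch, held at epsilon's last D, drains 34.6%. The hold splits the rest into G of 49.5%, above even X and L together.

Cedar, charged with 2.70 equiv against zeta's 2.6 equiv, I take as zeta continued for 20.0 h with D held at zeta's last reading, which brings X + L to 62.9%. The hold then leaves G at 14.8% and D at 22.2%. Zeta's last L/X puts X at 51.7%, more than either.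

The forecast says G at 50% for birch and X at 46% for cedar, lower than my 51.7% for cedar's X, and grounds birch thus: “Birch is limited by Q.” Q is the limiting reagent there, charged at 0.900 equiv.

The flask gives G at 50.5% in birch and X at 46.7% in cedar.

    G + Q ⇌ D (K = 10.0 L mol⁻¹, k = 0.260 L mol⁻¹ h⁻¹)
    D ⇌ X + Z (K = 0.630 M, k = 0.0310 h⁻¹)
    X ⇌ L (K = 0.350, k = 0.0210 h⁻¹)
    Q ⇌ J (K = 0.910, k = 0.0700 h⁻¹)

Birch's end amounts give a hold of 0.781, beside the 0.810 read earlier, and p there counts J. Cedar's X stands at 46.7%, and without the difference in equivalents of Q it is 26.3%, so that difference is the main reason for it. On cedar's neighbour read at 6.0 d, with G at 7.86% and D at 17.6%, the hold has risen above the earlier reading to 1.26.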